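**Retrosynthetic overview**

1. Target 22 ⇐ diol 20: acetate on C9–OH, then methacrylate on C8–OH.
2. Ten-membered carbocycle (last ring) ⇐ ring-closing metathesis at C1=C10 of the open-chain diene 19.
3. Key step, the C9–O bond ⇐ hydroxyl-directed singlet-oxygen ene reaction of the γ-hydroxy tiglate 17, which sets C9 and unveils the 2-methylene ester needed for ring closure; 17 ⇐ Wittig reaction on the C9 aldehyde.
4. γ-Lactone (second ring; C6, C7) ⇐ Barbier allylation with lactone ring switch between epoxy aldehyde 7 and the lactone-locked allyl bromide 12 (from diol 8 and acid 9 by esterification and metathesis).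
5. Epoxide (first ring; C4, C5) ⇐ Sharpless epoxidation of the Z-allylic alcohol 5, made from but-2-yn-1-ol.

Assumption: labels C1–C15 are the germacrane positions of the target (C6 lactone carbinol, C8 methacrylate carbon, C9 acetate carbon, C14 ester carbon); (2S)-but-3-ene-1,2-diol and but-3-en-1-ylzinc bromide solution are taken as purchased.

**Route**

Step 1
Reactants: 1 but-2-yn-1-ol
Product: 3 (2Z)-3-iodobut-2-en-1-ol, via cyclic vinylalanate 2 (not isolated)
Conditions: NaAlH2(OCH2CH2OMe)2, THF, 0 °C to rt; then I2, −78 to 0 °C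
Reagents that add atoms: iodine, [I][I]
Why: trans-hydroalumination of the propargylic alcohol through the five-membered alkoxyaluminate 2 puts aluminium on C3 cis to CH2OH, and iodinolysis with retention gives only the Z iodide.

Step 2
Reactants: 3 (2Z)-3-iodobut-2-en-1-ol; 4 but-3-en-1-ylzinc bromide
Product: 5 (2Z)-3-methylhepta-2,6-dien-1-ol
Conditions: Pd(dppf)Cl2 (3 mol%), 4 (2.5 equiv), THF, rt
Reagents that add atoms: none
Why: Negishi coupling proceeds with retention at the vinyl iodide, so the new chain (C3–C1) ends up cis to CH2OH (the Z alkene), and the bidentate phosphine suppresses β-hydride elimination.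

Step 3
Reactants: 5 (2Z)-3-methylhepta-2,6-dien-1-ol
Product: 6 [(2S,3R)-3-(but-3-en-1-yl)-3-methyloxiran-2-yl]methanol
Conditions: Ti(OiPr)4 (10 mol%), L-(+)-diethyl tartrate (12 mol%), t-BuOOH, 4 Å molecular sieves, CH2Cl2, −20 °C
Reagents that add atoms: tert-butyl hydroperoxide, CC(C)(C)OO
Why: Sharpless asymmetric epoxidation with L-(+)-tartrate gives the (2S,3R) cis-epoxide of a Z-trisubstituted allylic alcohol (as with nerol), setting C5 (S) and C4 (R), and leaves the isolated terminal alkene untouched.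

Step 4
Reactants: 6 [(2S,3R)-3-(but-3-en-1-yl)-3-methyloxiran-2-yl]methanol
Product: 7 (2R,3R)-3-(but-3-en-1-yl)-3-methyloxirane-2-carbaldehyde
Conditions: TEMPO (10 mol%), PhI(OAc)2, CH2Cl2, rt
Reagents that add atoms: none
Why: the TEMPO/PhI(OAc)2 oxidation stops at the aldehyde under nearly neutral conditions, so the epoxide and the C5 centre are not disturbed (the descriptor at C5 changes only because CHO outranks C4).

Step 5
Reactants: 8 (2S)-but-3-ene-1,2-diol; 9 2-(bromomethyl)prop-2-enoic acid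
Product: 11 (2S)-2-hydroxybut-3-en-1-yl 2-(bromomethyl)prop-2-enoate, via 2-(bromomethyl)prop-2-enoyl chloride 10 (not isolated)
Conditions: 9, (COCl)2, DMF (cat.), CH2Cl2, 0 °C to rt; then 8, 2,4,6-collidine, CH2Cl2, −78 to −40 °C
Reagents that add atoms: none
Why: O-acylation by the acid chloride at low temperature selects the primary hydroxyl, and the hindered base does not displace the allylic bromide; the C8 stereocentre comes from 8.

Step 6
Reactants: 11 (2S)-2-hydroxybut-3-en-1-yl 2-(bromomethyl)prop-2-enoate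
Product: 12 (5S)-3-(bromomethyl)-5-hydroxy-5,6-dihydro-2H-pyran-2-one
Conditions: second-generation Grubbs catalyst RuCl2(=CHPh)(H2IMes)(PCy3) (5 mol%), CH2Cl2 (5 mM), 40 °C
Reagents that add atoms: none
Why: ring-closing metathesis of the vinyl group with the acrylate-type alkene closes the six-membered unsaturated lactone, whose ring holds C8 cis to the carbonyl and trans to CH2Br.

Step 7
Reactants: 7 (2R,3R)-3-(but-3-en-1-yl)-3-methyloxirane-2-carbaldehyde; 12 (5S)-3-(bromomethyl)-5-hydroxy-5,6-dihydro-2H-pyran-2-one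
Product: 14 (4R,5S)-5-[(2S,3R)-3-(but-3-en-1-yl)-3-methyloxiran-2-yl]-4-[(1S)-1,2-dihydroxyethyl]-3-methylideneoxolan-2-one, via delta-lactone Barbier adduct 13 (not isolated)
Conditions: Zn dust, THF–sat. aq NH4Cl (1:1), 0 °C to rt; then 2-hydroxypyridine (20 mol%), toluene, 45 °C
Reagents that add atoms: none
Why: Proposed new method: a Barbier allylation by a lactone-locked 2-(bromomethyl)enoate that ends in a lactone ring switch; the allylzinc from 12 reacts at its ring carbon C7 through a closed six-membered transition state in which the ring holds C8 trans to the CH2–Zn terminus (an E-crotyl geometry that open-chain 2-(bromomethyl)alk-2-enoates do not have), so the anti C6/C7 adduct forms, the aldehyde is attacked on its Felkin–Anh face (anti to the epoxide C–O, setting C6) and the allyl unit on the face anti to the pseudoaxial C8–OH (setting C7), all three preferences converging on 13, whose C6–OH then attacks the δ-lactone carbonyl to give the more stable trans γ-lactone and free the C9 alcohol; closest known reaction type: zinc or indium Barbier additions of 2-(bromomethyl)acrylates and of 3-(bromomethyl)furan-2(5H)-one to aldehydes followed by lactonisation.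

Step 8
Reactants: 14 (4R,5S)-5-[(2S,3R)-3-(but-3-en-1-yl)-3-methyloxiran-2-yl]-4-[(1S)-1,2-dihydroxyethyl]-3-methylideneoxolan-2-one; 15 methyl 2-(triphenyl-lambda5-phosphanylidene)propanoate
Product: 17 methyl (2E,4R)-4-{(2S,3R)-2-[(2S,3R)-3-(but-3-en-1-yl)-3-methyloxiran-2-yl]-4-methylidene-5-oxooxolan-3-yl}-4-hydroxy-2-methylbut-2-enoate, via alpha-hydroxy aldehyde 16 (not isolated)
Conditions: TEMPO (20 mol%), PhI(OAc)2, CH2Cl2, rt; then 15, rt
Reagents that add atoms: none
Why: TEMPO/PhI(OAc)2 oxidises only the primary alcohol, and the stabilised ylide traps the α-hydroxy aldehyde at once under neutral conditions (no epimerisation at C8) in an E-selective Wittig reaction that places C8 trans to the ester.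

Step 9
Reactants: 17 methyl (2E,4R)-4-{(2S,3R)-2-[(2S,3R)-3-(but-3-en-1-yl)-3-methyloxiran-2-yl]-4-methylidene-5-oxooxolan-3-yl}-4-hydroxy-2-methylbut-2-enoate
Product: 19 methyl (3S,4S)-4-{(2S,3R)-2-[(2S,3R)-3-(but-3-en-1-yl)-3-methyloxiran-2-yl]-4-methylidene-5-oxooxolan-3-yl}-3,4-dihydroxy-2-methylidenebutanoate, via allylic hydroperoxide 18 (not isolated)
Conditions: O2, visible light, tetraphenylporphyrin (1 mol%), CCl4, 0 °C; then PPh3, 0 °C
Reagents that add atoms: dioxygen, O=O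
Why: hydroxyl-directed Schenck ene reaction, in which singlet oxygen adds to C9 on the face syn to the hydrogen-bonding C8–OH in the conformer that relieves 1,3-allylic strain (threo, 9S) and takes hydrogen only from the methyl group geminal to the ester, so the C9–O bond and the 2-methylene ester form together; the terminal alkene and the lactone methylene are inert, and PPh3 reduces the hydroperoxide.

Step 10
Reactants: 19 methyl (3S,4S)-4-{(2S,3R)-2-[(2S,3R)-3-(but-3-en-1-yl)-3-methyloxiran-2-yl]-4-methylidene-5-oxooxolan-3-yl}-3,4-dihydroxy-2-methylidenebutanoate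
Product: 20 methyl (1(10)E,4R,5S,6S,7R,8S,9S)-4,5-epoxy-8,9-dihydroxygermacra-1(10),11(13)-dien-12,6-olid-14-oate (ring-cis C1=C10)
Conditions: second-generation Hoveyda–Grubbs catalyst RuCl2(H2IMes)(=CH-C6H4-2-OiPr) (10 mol%), 1,4-benzoquinone (20 mol%), toluene (1 mM), 70 °C
Reagents that add atoms: none
Why: ring-closing metathesis, in which the carbene formed at the terminal C1 vinyl group closes onto the 2-methylene ester (helped by the free allylic C9–OH) while closure onto the lactone methylene would need a bridgehead alkene; the trans lactone and cis epoxide pre-organise the chain, and the less strained ring-cis, tiglate-type alkene (C2 cis to C9) is expected.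

Step 11
Reactants: 20 methyl (1(10)E,4R,5S,6S,7R,8S,9S)-4,5-epoxy-8,9-dihydroxygermacra-1(10),11(13)-dien-12,6-olid-14-oate
Product: 21 methyl (1(10)E,4R,5S,6S,7R,8S,9S)-9-acetoxy-4,5-epoxy-8-hydroxygermacra-1(10),11(13)-dien-12,6-olid-14-oate
Conditions: Ac2O (1.05 equiv), 2,4,6-collidine, CH2Cl2, −40 to −20 °C
Reagents that add atoms: acetic anhydride, CC(=O)OC(C)=O
Why: site-selective O-acylation, because the allylic C9–OH next to the planar C10 is less hindered than the C8–OH next to the ring-fusion carbon C7, so one equivalent of anhydride at low temperature should give the 9-monoacetate.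

Step 12
Reactants: 21 methyl (1(10)E,4R,5S,6S,7R,8S,9S)-9-acetoxy-4,5-epoxy-8-hydroxygermacra-1(10),11(13)-dien-12,6-olid-14-oate
Product: 22 methyl (1(10)E,4R,5S,6S,7R,8S,9S)-9-acetoxy-4,5-epoxy-8-(2-methylprop-2-enoyloxy)germacra-1(10),11(13)-dien-12,6-olid-14-oate (target)
Conditions: methacrylic anhydride, DMAP (20 mol%), Et3N, CH2Cl2, 0 °C
Reagents that add atoms: methacrylic anhydride, C=C(C)C(=O)OC(=O)C(C)=C
Why: DMAP-catalysed acylation of the remaining secondary alcohol at 0 °C is faster than acetyl migration or lactonisation onto the C14 ester and gives the target.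

**Compound list**

1 | but-2-yn-1-ol | CC#CCO | starting material
2 | sodium 2,2-bis(2-methoxyethoxy)-3-methyl-2,5-dihydro-1,2-oxaluminol-2-uide (cyclic vinylalanate) | CC1=CCO[Al-]1(OCCOC)OCCOC.[Na+] | intermediate
3 | (2Z)-3-iodobut-2-en-1-ol | OC/C=C(C)\I | intermediate
4 | but-3-en-1-ylzinc bromide | C=CCC[Zn]Br | starting material
5 | (2Z)-3-methylhepta-2,6-dien-1-ol | OC/C=C(C)\CCC=C | intermediate
6 | [(2S,3R)-3-(but-3-en-1-yl)-3-methyloxiran-2-yl]methanol | OC[C@@H]1O[C@]1(C)CCC=C | intermediate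
7 | (2R,3R)-3-(but-3-en-1-yl)-3-methyloxirane-2-carbaldehyde | O=C[C@@H]1O[C@]1(C)CCC=C | intermediate
8 | (2S)-but-3-ene-1,2-diol | OC[C@@H](O)C=C | starting material
9 | 2-(bromomethyl)prop-2-enoic acid | C=C(CBr)C(=O)O | starting material
10 | 2-(bromomethyl)prop-2-enoyl chloride | C=C(CBr)C(=O)Cl | intermediate
11 | (2S)-2-hydroxybut-3-en-1-yl 2-(bromomethyl)prop-2-enoate | C=C(CBr)C(=O)OC[C@@H](O)C=C | intermediate
12 | (5S)-3-(bromomethyl)-5-hydroxy-5,6-dihydro-2H-pyran-2-one | O=C1OC[C@@H](O)C=C1CBr | intermediate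
13 | (4R,5S)-5-hydroxy-4-{(S)-hydroxy[(2S,3R)-3-(but-3-en-1-yl)-3-methyloxiran-2-yl]methyl}-3-methylideneoxan-2-one | C=C1C(=O)OC[C@@H](O)[C@@H]1[C@H](O)[C@@H]2O[C@]2(C)CCC=C | intermediate
14 | (4R,5S)-5-[(2S,3R)-3-(but-3-en-1-yl)-3-methyloxiran-2-yl]-4-[(1S)-1,2-dihydroxyethyl]-3-methylideneoxolan-2-one | C=C1C(=O)O[C@H]([C@@H]2O[C@]2(C)CCC=C)[C@H]1[C@H](O)CO | intermediate
15 | methyl 2-(triphenyl-lambda5-phosphanylidene)propanoate | COC(=O)C(C)=P(c1ccccc1)(c1ccccc1)c1ccccc1 | starting material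
16 | (2S)-2-{(2S,3R)-2-[(2S,3R)-3-(but-3-en-1-yl)-3-methyloxiran-2-yl]-4-methylidene-5-oxooxolan-3-yl}-2-hydroxyacetaldehyde | C=C1C(=O)O[C@H]([C@@H]2O[C@]2(C)CCC=C)[C@H]1[C@H](O)C=O | intermediate
17 | methyl (2E,4R)-4-{(2S,3R)-2-[(2S,3R)-3-(but-3-en-1-yl)-3-methyloxiran-2-yl]-4-methylidene-5-oxooxolan-3-yl}-4-hydroxy-2-methylbut-2-enoate | C=C1C(=O)O[C@H]([C@@H]2O[C@]2(C)CCC=C)[C@H]1[C@H](O)/C=C(\C)C(=O)OC | intermediate
18 | methyl (3S,4S)-4-{(2S,3R)-2-[(2S,3R)-3-(but-3-en-1-yl)-3-methyloxiran-2-yl]-4-methylidene-5-oxooxolan-3-yl}-3-hydroperoxy-4-hydroxy-2-methylidenebutanoate | C=C1C(=O)O[C@H]([C@@H]2O[C@]2(C)CCC=C)[C@H]1[C@H](O)[C@@H](OO)C(=C)C(=O)OC | intermediate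
19 | methyl (3S,4S)-4-{(2S,3R)-2-[(2S,3R)-3-(but-3-en-1-yl)-3-methyloxiran-2-yl]-4-methylidene-5-oxooxolan-3-yl}-3,4-dihydroxy-2-methylidenebutanoate | C=C1C(=O)O[C@H]([C@@H]2O[C@]2(C)CCC=C)[C@H]1[C@H](O)[C@@H](O)C(=C)C(=O)OC | intermediate
20 | methyl (1(10)E,4R,5S,6S,7R,8S,9S)-4,5-epoxy-8,9-dihydroxygermacra-1(10),11(13)-dien-12,6-olid-14-oate | O[C@H]1[C@H]2C(=C)C(=O)O[C@@H]2[C@@H]2O[C@]2(C)CC/C=C(/C(=O)OC)[C@@H]1O | intermediate
21 | methyl (1(10)E,4R,5S,6S,7R,8S,9S)-9-acetoxy-4,5-epoxy-8-hydroxygermacra-1(10),11(13)-dien-12,6-olid-14-oate | O[C@H]1[C@H]2C(=C)C(=O)O[C@@H]2[C@@H]2O[C@]2(C)CC/C=C(/C(=O)OC)[C@@H]1OC(C)=O | intermediate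
22 | methyl (1(10)E,4R,5S,6S,7R,8S,9S)-9-acetoxy-4,5-epoxy-8-(2-methylprop-2-enoyloxy)germacra-1(10),11(13)-dien-12,6-olid-14-oate | C=C(C)C(=O)O[C@H]1[C@H]2C(=C)C(=O)O[C@@H]2[C@@H]2O[C@]2(C)CC/C=C(/C(=O)OC)[C@@H]1OC(C)=O | target

**Step count and risks**

Total step count: 12. Longest linear sequence: 10 (steps 1–4, then 7–12); the reagent branch is steps 5–6.

Steps most likely to fail:

Step 7 (the proposed new step). The risks are chelation of zinc by the free C8–OH eroding the facial selectivity, and an incomplete lactone switch. Fallback with known chemistry, setting out from 7 and coming back at 14: (R)-2,3-O-isopropylideneglyceraldehyde is homologated with dimethyl (1-diazo-2-oxopropyl)phosphonate and K2CO3 in MeOH to (4S)-4-ethynyl-2,2-dimethyl-1,3-dioxolane F1, which n-BuLi and ClCO2Me convert into methyl 3-[(4S)-2,2-dimethyl-1,3-dioxolan-4-yl]prop-2-ynoate F2. syn-Hydroalumination (i-Bu2AlH, HMPA, THF, 0 °C) and trapping with ICH2B(pin) give the allylboronate methyl (2Z)-3-[(4S)-2,2-dimethyl-1,3-dioxolan-4-yl]-2-[(4,4,5,5-tetramethyl-1,3,2-dioxaborolan-2-yl)methyl]prop-2-enoate F3, in which C8 is trans to the CH2B terminus. Heating F3 with 7 in toluene at 80 °C (closed-transition-state anti allylboration, then lactonisation) gives the acetonide lactone (4R,5S)-5-[(2S,3R)-3-(but-3-en-1-yl)-3-methyloxiran-2-yl]-4-[(4S)-2,2-dimethyl-1,3-dioxolan-4-yl]-3-methylideneoxolan-2-one F4, and 80% aqueous AcOH at 0–20 °C removes the acetonide to give 14.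

Step 10. Closing a ten-membered ring onto a 1,1-disubstituted acrylate may stall or give dimers. Fallback, setting out from 14 and coming back at 20: ozonolysis of the terminal vinyl group of 14 (O3, CH2Cl2–MeOH, −78 °C, Sudan red end point; Me2S) gives 3-[(2R,3S)-3-{(2S,3R)-3-[(1S)-1,2-dihydroxyethyl]-4-methylidene-5-oxooxolan-2-yl}-2-methyloxiran-2-yl]propanal F5. Iodination–Wittig olefination (Ph3P=CHCO2Me, N-iodosuccinimide, K2CO3, CH2Cl2; then F5) gives methyl (2Z)-5-[(2R,3S)-3-{(2S,3R)-3-[(1S)-1,2-dihydroxyethyl]-4-methylidene-5-oxooxolan-2-yl}-2-methyloxiran-2-yl]-2-iodopent-2-enoate F6. TEMPO/PhI(OAc)2 oxidises its primary alcohol to the hydroxy aldehyde methyl (2Z)-5-[(2R,3S)-3-{(2S,3R)-3-[(1S)-1-hydroxy-2-oxoethyl]-4-methylidene-5-oxooxolan-2-yl}-2-methyloxiran-2-yl]-2-iodopent-2-enoate F7. A Nozaki–Hiyama–Kishi macrocyclisation (CrCl2, NiCl2 1 mol%, DMSO–THF, 2 mM, rt) then forms C9–C10 with retention of alkene geometry and gives 20. The threo diol is expected from addition to the chromium alkoxide chelate; the C9 epimer, if formed, is separated.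

Step 11. The two secondary hydroxyls may not differ enough, and acetyl migration can scramble the esters. Fallback, setting out from 20 and coming back at 22, with the esters installed in the reverse order through a silyl ether: TBSCl, imidazole, DMF, 0 °C gives methyl (1(10)E,4R,5S,6S,7R,8S,9S)-9-(tert-butyldimethylsilyloxy)-4,5-epoxy-8-hydroxygermacra-1(10),11(13)-dien-12,6-olid-14-oate F8. Methacrylic anhydride, DMAP, Et3N gives the 8-methacrylate methyl (1(10)E,4R,5S,6S,7S,8S,9S)-9-(tert-butyldimethylsilyloxy)-4,5-epoxy-8-(2-methylprop-2-enoyloxy)germacra-1(10),11(13)-dien-12,6-olid-14-oate F9. HF·pyridine/pyridine, THF, 0 °C gives methyl (1(10)E,4R,5S,6S,7R,8S,9S)-4,5-epoxy-9-hydroxy-8-(2-methylprop-2-enoyloxy)germacra-1(10),11(13)-dien-12,6-olid-14-oate F10, and Ac2O, DMAP, CH2Cl2, 0 °C gives 22.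

**Further compounds**

F1 | step 7 | (4S)-4-ethynyl-2,2-dimethyl-1,3-dioxolane | C#C[C@H]1COC(C)(C)O1
F2 | step 7 | methyl 3-[(4S)-2,2-dimethyl-1,3-dioxolan-4-yl]prop-2-ynoate | COC(=O)C#C[C@H]1COC(C)(C)O1
F3 | step 7 | methyl (2Z)-3-[(4S)-2,2-dimethyl-1,3-dioxolan-4-yl]-2-[(4,4,5,5-tetramethyl-1,3,2-dioxaborolan-2-yl)methyl]prop-2-enoate | COC(=O)/C(CB1OC(C)(C)C(C)(C)O1)=C\[C@H]1COC(C)(C)O1
F4 | step 7 | (4R,5S)-5-[(2S,3R)-3-(but-3-en-1-yl)-3-methyloxiran-2-yl]-4-[(4S)-2,2-dimethyl-1,3-dioxolan-4-yl]-3-methylideneoxolan-2-one | C=C1C(=O)O[C@H]([C@@H]2O[C@]2(C)CCC=C)[C@H]1[C@H]3COC(C)(C)O3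
F5 | step 10 | 3-[(2R,3S)-3-{(2S,3R)-3-[(1S)-1,2-dihydroxyethyl]-4-methylidene-5-oxooxolan-2-yl}-2-methyloxiran-2-yl]propanal | C=C1C(=O)O[C@H]([C@@H]2O[C@]2(C)CCC=O)[C@H]1[C@H](O)CO
F6 | step 10 | methyl (2Z)-5-[(2R,3S)-3-{(2S,3R)-3-[(1S)-1,2-dihydroxyethyl]-4-methylidene-5-oxooxolan-2-yl}-2-methyloxiran-2-yl]-2-iodopent-2-enoate | C=C1C(=O)O[C@H]([C@@H]2O[C@]2(C)CC/C=C(\I)C(=O)OC)[C@H]1[C@H](O)CO
F7 | step 10 | methyl (2Z)-5-[(2R,3S)-3-{(2S,3R)-3-[(1S)-1-hydroxy-2-oxoethyl]-4-methylidene-5-oxooxolan-2-yl}-2-methyloxiran-2-yl]-2-iodopent-2-enoate | C=C1C(=O)O[C@H]([C@@H]2O[C@]2(C)CC/C=C(\I)C(=O)OC)[C@H]1[C@H](O)C=O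
F8 | step 11 | methyl (1(10)E,4R,5S,6S,7R,8S,9S)-9-(tert-butyldimethylsilyloxy)-4,5-epoxy-8-hydroxygermacra-1(10),11(13)-dien-12,6-olid-14-oate | O[C@H]1[C@H]2C(=C)C(=O)O[C@@H]2[C@@H]2O[C@]2(C)CC/C=C(/C(=O)OC)[C@@H]1O[Si](C)(C)C(C)(C)C
F9 | step 11 | methyl (1(10)E,4R,5S,6S,7S,8S,9S)-9-(tert-butyldimethylsilyloxy)-4,5-epoxy-8-(2-methylprop-2-enoyloxy)germacra-1(10),11(13)-dien-12,6-olid-14-oate | C=C(C)C(=O)O[C@H]1[C@H]2C(=C)C(=O)O[C@@H]2[C@@H]2O[C@]2(C)CC/C=C(/C(=O)OC)[C@@H]1O[Si](C)(C)C(C)(C)C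
F10 | step 11 | methyl (1(10)E,4R,5S,6S,7R,8S,9S)-4,5-epoxy-9-hydroxy-8-(2-methylprop-2-enoyloxy)germacra-1(10),11(13)-dien-12,6-olid-14-oate | C=C(C)C(=O)O[C@H]1[C@H]2C(=C)C(=O)O[C@@H]2[C@@H]2O[C@]2(C)CC/C=C(/C(=O)OC)[C@@H]1O
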